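The seven-membered ring is cut at C7–C8 and C9–C10 (numbering: C1 methyl-bearing fusion carbon, C4 isopropyl carbinol, C5 fusion CH, C6 ester carbon, C8=C9 alkene). Ring carbons C10–C1–C5–C6–C7 are stored in a vinylcyclopropane whose three-membered ring (C1, C5, C10) is fused to the cyclopentane and whose vinyl group is the C6 enol ether; C8=C9 comes from a silylpropyne. One rhodium-catalysed [5+2] cycloaddition forms both bonds, closes the cycloheptadiene and leaves C6 as a masked ketone. The precursor is an enantiopure 1-(1-silyloxyvinyl)-5-methylbicyclo[3.1.0]hexane with the C4 silyl ether anti to the cyclopropane methylene; the alkyne carries a fluoride-labile benzyldimethylsilyl group.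

Key step: step 10

Remark: C2 and C3 are the cyclopentane CH2 groups, C7 and C10 the cycloheptene CH2 groups; β is the face of the C1 methyl group, α the opposite face; compound 1 is assumed to be bought as such.

Step 1
Reactants: 1 2-bromo-3-methylcyclopent-2-en-1-one; 2 isopropylmagnesium chloride
Product: 3 rac-2-bromo-3-methyl-1-(propan-2-yl)cyclopent-2-en-1-ol
Conditions: iPrMgCl, CeCl3 (anhydrous), THF, −78 °C; then H2O
Reagents that add atoms: isopropylmagnesium chloride, CC(C)[Mg]Cl
Why: Organocerium 1,2-addition (Grignard reagent premixed with CeCl3) to the enone carbonyl should outrun enolisation, β-hydride reduction and bromine–magnesium exchange and give the racemic tertiary allylic alcohol that becomes the C4 carbinol.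

Step 2
Reactants: 3 rac-2-bromo-3-methyl-1-(propan-2-yl)cyclopent-2-en-1-ol
Product: 4 (1R)-2-bromo-3-methyl-1-(propan-2-yl)cyclopent-2-en-1-ol
Conditions: preparative SFC, amylose tris(3,5-dimethylphenylcarbamate) stationary phase, CO2/iPrOH
Reagents that add atoms: none
Why: Resolution of the racemate by chromatography on a chiral stationary phase should deliver the (R)-alcohol, whose carbinol carbon is C4 and is the only source of absolute configuration in the route.

Step 3
Reactants: 4 (1R)-2-bromo-3-methyl-1-(propan-2-yl)cyclopent-2-en-1-ol; 5 triethylsilyl trifluoromethanesulfonate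
Product: 6 {[(1R)-2-bromo-3-methyl-1-(propan-2-yl)cyclopent-2-en-1-yl]oxy}triethylsilane
Conditions: Et3SiOTf, 2,6-lutidine, CH2Cl2, −78 to 0 °C
Reagents that add atoms: triethylsilyl trifluoromethanesulfonate, CC[Si](CC)(CC)OS(=O)(=O)C(F)(F)F
Why: Silyl ether formation with the silyl triflate and a hindered pyridine base should protect the crowded tertiary hydroxyl, which would otherwise act as a directing group in step 6 and later serves to shield the β-face.

Step 4
Reactants: 6 {[(1R)-2-bromo-3-methyl-1-(propan-2-yl)cyclopent-2-en-1-yl]oxy}triethylsilane; 7 N-methoxy-N-methylacetamide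
Product: 9 1-[(5R)-2-methyl-5-(propan-2-yl)-5-(triethylsilyloxy)cyclopent-1-en-1-yl]ethan-1-one, via alkenyllithium 8 (not isolated)
Conditions: t-BuLi (2.1 equiv), THF, −78 °C; then 7, −78 to 0 °C; H2O
Reagents that add atoms: N-methoxy-N-methylacetamide, CC(=O)N(C)OC
Why: Bromine–lithium exchange followed by acylation of the alkenyllithium with the N-methoxy-N-methylamide (Weinreb ketone synthesis) should install the acetyl group (C6 and C7) without over-addition and without touching C4.

Step 5
Reactants: 9 1-[(5R)-2-methyl-5-(propan-2-yl)-5-(triethylsilyloxy)cyclopent-1-en-1-yl]ethan-1-one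
Product: 10 (1R)-1-[(5R)-2-methyl-5-(propan-2-yl)-5-(triethylsilyloxy)cyclopent-1-en-1-yl]ethan-1-ol
Conditions: (S)-1-methyl-3,3-diphenyltetrahydro-1H,3H-pyrrolo[1,2-c][1,3,2]oxazaborole (0.2 equiv), catecholborane, toluene, −78 to −40 °C
Reagents that add atoms: none
Why: Corey–Bakshi–Shibata reduction, in which the tetrasubstituted alkenyl group acts as the large substituent, should give the (R)-configured C6 carbinol under reagent control, a temporary stereocentre needed only to steer step 6.

Step 6
Reactants: 10 (1R)-1-[(5R)-2-methyl-5-(propan-2-yl)-5-(triethylsilyloxy)cyclopent-1-en-1-yl]ethan-1-ol; 11 diiodomethane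
Product: 12 (1R)-1-[(1S,2R,5R)-5-methyl-2-(propan-2-yl)-2-(triethylsilyloxy)bicyclo[3.1.0]hexan-1-yl]ethan-1-ol
Conditions: Et2Zn, CH2I2, CH2Cl2, 0 °C to rt
Reagents that add atoms: diiodomethane, ICI
Why: In this hydroxyl-directed Simmons–Smith cyclopropanation (Furukawa reagent) allylic 1,3-strain with the C1 methyl group holds the carbinol hydrogen in the alkene plane, so the (R)-configured zinc alkoxide lies on the α-face, anti to the C4 silyl ether, and should deliver the methylene (C10) there, which sets C1 and C5 with the C1 methyl cis to the C4 oxygen.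

Step 7
Reactants: 12 (1R)-1-[(1S,2R,5R)-5-methyl-2-(propan-2-yl)-2-(triethylsilyloxy)bicyclo[3.1.0]hexan-1-yl]ethan-1-ol
Product: 13 1-[(1R,2R,5R)-5-methyl-2-(propan-2-yl)-2-(triethylsilyloxy)bicyclo[3.1.0]hexan-1-yl]ethan-1-one
Conditions: Dess–Martin periodinane, NaHCO3, CH2Cl2, 0 °C to rt
Reagents that add atoms: none
Why: Dess–Martin oxidation under buffered, non-acidic conditions should return the methyl ketone without opening the cyclopropylcarbinyl system and erases the auxiliary C6 stereocentre.

Step 8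
Reactants: 13 1-[(1R,2R,5R)-5-methyl-2-(propan-2-yl)-2-(triethylsilyloxy)bicyclo[3.1.0]hexan-1-yl]ethan-1-one; 14 tert-butyldimethylsilyl trifluoromethanesulfonate
Product: 15 tert-butyl({1-[(1S,2R,5R)-5-methyl-2-(propan-2-yl)-2-(triethylsilyloxy)bicyclo[3.1.0]hexan-1-yl]ethenyl}oxy)dimethylsilane
Conditions: t-BuMe2SiOTf, Et3N, CH2Cl2, 0 °C
Reagents that add atoms: tert-butyldimethylsilyl trifluoromethanesulfonate, CC(C)(C)[Si](C)(C)OS(=O)(=O)C(F)(F)F
Why: Soft enolisation and O-silylation can only go towards the methyl group because C5 is quaternary, so the 2-silyloxy vinylcyclopropane should form regiospecifically.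

Step 9
Reactants: 16 prop-1-yn-1-ylmagnesium bromide; 17 benzylchlorodimethylsilane
Product: 18 benzyldimethyl(prop-1-yn-1-yl)silane
Conditions: THF, 0 °C to rt
Reagents that add atoms: benzylchlorodimethylsilane, C[Si](C)(Cl)Cc1ccccc1
Why: Nucleophilic substitution at silicon by the alkynyl Grignard reagent should give a silylpropyne whose bulky silyl group steers the regiochemistry of step 10 and can later be removed with fluoride instead of acid.

Step 10
Reactants: 15 tert-butyl({1-[(1S,2R,5R)-5-methyl-2-(propan-2-yl)-2-(triethylsilyloxy)bicyclo[3.1.0]hexan-1-yl]ethenyl}oxy)dimethylsilane; 18 benzyldimethyl(prop-1-yn-1-yl)silane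
Product: 19 {[(3R,8aR)-7-[benzyl(dimethyl)silyl]-6,8a-dimethyl-3-(propan-2-yl)-3-(triethylsilyloxy)-1,2,3,5,8,8a-hexahydroazulen-4-yl]oxy}(tert-butyl)dimethylsilane
Conditions: [Rh(CO)2Cl]2 (5 mol %), 18 (3 equiv), ClCH2CH2Cl, 70 °C
Reagents that add atoms: none
Why: Monovalent rhodium from [Rh(CO)2Cl]2 binds the C6=C7 enol ether alkene of 15 and inserts into the adjacent cyclopropane bond C5–C10, giving a rhodacycle with a Rh–C10 σ-bond and an allyl unit over C5–C6–C7; alkyne 18 then inserts at the allyl terminus (C7–C8). The closest known reaction type is the rhodium-catalysed intermolecular [5+2] cycloaddition of vinylcyclopropanes with alkynes, applied here to a ring-fused member bearing a silyloxy group on the vinyl carbon. The seven-membered ring is closed by C(sp2)–C(sp3) reductive elimination (C9–C10) from the eight-membered rhodacycle, which leaves the C5=C6 enol ether and the C8=C9 alkene in place. No stereocentre is created: C1 and C4 are carried through unchanged and C5 becomes trigonal. Cleavage of C5–C10 over the ring-fusion bond C5–C1 is secured because the latter would place rhodium on the quaternary C1, and the rhodacycle has no β-hydrogen on C1 through which it could decompose. The alkyne orientation is secured by the bulky silyl group, which stays on the rhodium-bound carbon (future C9) so that the methyl-bearing carbon bonds to C7.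

Step 11
Reactants: 19 {[(3R,8aR)-7-[benzyl(dimethyl)silyl]-6,8a-dimethyl-3-(propan-2-yl)-3-(triethylsilyloxy)-1,2,3,5,8,8a-hexahydroazulen-4-yl]oxy}(tert-butyl)dimethylsilane
Product: 21 (3R,3aR,8aR)-7-[benzyl(dimethyl)silyl]-3-hydroxy-6,8a-dimethyl-3-(propan-2-yl)-2,3,3a,5,8,8a-hexahydroazulen-4(1H)-one, via silyl-protected ketone 20 (not isolated)
Conditions: HF·pyridine, pyridine, THF, 0 °C to rt
Reagents that add atoms: none
Why: Hydrolysis of the silyl enol ether starts with protonation at C5, expected from the α-face because the β-face carries the C1 methyl group and the still intact C4 silyl ether, so the trans-fused ketone should form before the slower desilylation of the tertiary triethylsilyl ether, under buffered conditions mild enough for the β-hydroxy ketone and the β,γ-unsaturated ketone.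

Step 12
Reactants: 21 (3R,3aR,8aR)-7-[benzyl(dimethyl)silyl]-3-hydroxy-6,8a-dimethyl-3-(propan-2-yl)-2,3,3a,5,8,8a-hexahydroazulen-4(1H)-one
Product: 22 (3R,3aS,4S,8aR)-7-[benzyl(dimethyl)silyl]-6,8a-dimethyl-3-(propan-2-yl)-1,2,3,3a,4,5,8,8a-octahydroazulene-3,4-diol
Conditions: Me4NBH(OAc)3, MeCN/AcOH, −20 °C to rt
Reagents that add atoms: none
Why: In this hydroxyl-directed reduction (Evans–Saksena reduction) the C4 hydroxyl exchanges onto boron and passes hydride to the C6 carbonyl through a six-membered transition state on the face it can reach, which should place the new C6–H β and the C6 hydroxyl α, anti to the C4 hydroxyl.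

Step 13
Reactants: 22 (3R,3aS,4S,8aR)-7-[benzyl(dimethyl)silyl]-6,8a-dimethyl-3-(propan-2-yl)-1,2,3,3a,4,5,8,8a-octahydroazulene-3,4-diol
Product: 23 (3R,3aS,4S,8aR)-6,8a-dimethyl-3-(propan-2-yl)-1,2,3,3a,4,5,8,8a-octahydroazulene-3,4-diol
Conditions: Bu4NF, THF, 0 to 40 °C
Reagents that add atoms: none
Why: Fluoride-induced protodesilylation of the alkenyl benzyldimethylsilane (loss of the benzyl group, then cleavage of the alkenyl–silicon bond with the alkene staying in place) should unveil the C8=C9 alkene under non-acidic conditions that the tertiary alcohol tolerates.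

Step 14
Reactants: 23 (3R,3aS,4S,8aR)-6,8a-dimethyl-3-(propan-2-yl)-1,2,3,3a,4,5,8,8a-octahydroazulene-3,4-diol; 24 2-(acetyloxy)benzoyl chloride
Product: 26 (3R,3aS,4S,8aR)-3-hydroxy-6,8a-dimethyl-3-(propan-2-yl)-1,2,3,3a,4,5,8,8a-octahydroazulen-4-yl 2-hydroxybenzoate (CNP0379621.1), via acetylsalicylate 25 (not isolated)
Conditions: 24, 4-(dimethylamino)pyridine, pyridine, CH2Cl2, 0 °C to rt; then pyrrolidine, 0 °C
Reagents that add atoms: 2-(acetyloxy)benzoyl chloride, CC(=O)Oc1ccccc1C(Cl)=O
Why: Acyl transfer catalysed by 4-(dimethylamino)pyridine should esterify only the secondary C6 hydroxyl, the tertiary C4 hydroxyl being inert, and aminolysis of the much more reactive aryl acetate by pyrrolidine in the same flask should then free the phenol.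

Compound list
1 | 2-bromo-3-methylcyclopent-2-en-1-one | CC1=C(Br)C(=O)CC1 | starting material
2 | isopropylmagnesium chloride | CC(C)[Mg]Cl | starting material
3 | rac-2-bromo-3-methyl-1-(propan-2-yl)cyclopent-2-en-1-ol | CC1=C(Br)C(O)(C(C)C)CC1 | intermediate
4 | (1R)-2-bromo-3-methyl-1-(propan-2-yl)cyclopent-2-en-1-ol | CC1=C(Br)[C@](O)(C(C)C)CC1 | intermediate
5 | triethylsilyl trifluoromethanesulfonate | CC[Si](CC)(CC)OS(=O)(=O)C(F)(F)F | starting material
6 | {[(1R)-2-bromo-3-methyl-1-(propan-2-yl)cyclopent-2-en-1-yl]oxy}triethylsilane | CC1=C(Br)[C@](O[Si](CC)(CC)CC)(C(C)C)CC1 | intermediate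
7 | N-methoxy-N-methylacetamide | CC(=O)N(C)OC | starting material
8 | [(5R)-2-methyl-5-(propan-2-yl)-5-(triethylsilyloxy)cyclopent-1-en-1-yl]lithium | CC1=C([Li])[C@](O[Si](CC)(CC)CC)(C(C)C)CC1 | intermediate
9 | 1-[(5R)-2-methyl-5-(propan-2-yl)-5-(triethylsilyloxy)cyclopent-1-en-1-yl]ethan-1-one | CC(=O)C1=C(C)CC[C@@]1(O[Si](CC)(CC)CC)C(C)C | intermediate
10 | (1R)-1-[(5R)-2-methyl-5-(propan-2-yl)-5-(triethylsilyloxy)cyclopent-1-en-1-yl]ethan-1-ol | C[C@@H](O)C1=C(C)CC[C@@]1(O[Si](CC)(CC)CC)C(C)C | intermediate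
11 | diiodomethane | ICI | starting material
12 | (1R)-1-[(1S,2R,5R)-5-methyl-2-(propan-2-yl)-2-(triethylsilyloxy)bicyclo[3.1.0]hexan-1-yl]ethan-1-ol | C[C@@H](O)[C@]12C[C@@]1(C)CC[C@@]2(O[Si](CC)(CC)CC)C(C)C | intermediate
13 | 1-[(1R,2R,5R)-5-methyl-2-(propan-2-yl)-2-(triethylsilyloxy)bicyclo[3.1.0]hexan-1-yl]ethan-1-one | CC(=O)[C@]12C[C@@]1(C)CC[C@@]2(O[Si](CC)(CC)CC)C(C)C | intermediate
14 | tert-butyldimethylsilyl trifluoromethanesulfonate | CC(C)(C)[Si](C)(C)OS(=O)(=O)C(F)(F)F | starting material
15 | tert-butyl({1-[(1S,2R,5R)-5-methyl-2-(propan-2-yl)-2-(triethylsilyloxy)bicyclo[3.1.0]hexan-1-yl]ethenyl}oxy)dimethylsilane | C=C(O[Si](C)(C)C(C)(C)C)[C@]12C[C@@]1(C)CC[C@@]2(O[Si](CC)(CC)CC)C(C)C | intermediate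
16 | prop-1-yn-1-ylmagnesium bromide | CC#C[Mg]Br | starting material
17 | benzylchlorodimethylsilane | C[Si](C)(Cl)Cc1ccccc1 | starting material
18 | benzyldimethyl(prop-1-yn-1-yl)silane | CC#C[Si](C)(C)Cc1ccccc1 | intermediate
19 | {[(3R,8aR)-7-[benzyl(dimethyl)silyl]-6,8a-dimethyl-3-(propan-2-yl)-3-(triethylsilyloxy)-1,2,3,5,8,8a-hexahydroazulen-4-yl]oxy}(tert-butyl)dimethylsilane | CC1=C([Si](C)(C)Cc3ccccc3)C[C@@]2(C)CC[C@@](O[Si](CC)(CC)CC)(C(C)C)C2=C(O[Si](C)(C)C(C)(C)C)C1 | intermediate
20 | (3R,3aR,8aR)-7-[benzyl(dimethyl)silyl]-6,8a-dimethyl-3-(propan-2-yl)-3-(triethylsilyloxy)-2,3,3a,5,8,8a-hexahydroazulen-4(1H)-one | CC1=C([Si](C)(C)Cc3ccccc3)C[C@@]2(C)CC[C@@](O[Si](CC)(CC)CC)(C(C)C)[C@@H]2C(=O)C1 | intermediate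
21 | (3R,3aR,8aR)-7-[benzyl(dimethyl)silyl]-3-hydroxy-6,8a-dimethyl-3-(propan-2-yl)-2,3,3a,5,8,8a-hexahydroazulen-4(1H)-one | CC1=C([Si](C)(C)Cc3ccccc3)C[C@@]2(C)CC[C@@](O)(C(C)C)[C@@H]2C(=O)C1 | intermediate
22 | (3R,3aS,4S,8aR)-7-[benzyl(dimethyl)silyl]-6,8a-dimethyl-3-(propan-2-yl)-1,2,3,3a,4,5,8,8a-octahydroazulene-3,4-diol | CC1=C([Si](C)(C)Cc3ccccc3)C[C@@]2(C)CC[C@@](O)(C(C)C)[C@@H]2[C@@H](O)C1 | intermediate
23 | (3R,3aS,4S,8aR)-6,8a-dimethyl-3-(propan-2-yl)-1,2,3,3a,4,5,8,8a-octahydroazulene-3,4-diol | CC1=CC[C@@]2(C)CC[C@@](O)(C(C)C)[C@@H]2[C@@H](O)C1 | intermediate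
24 | 2-(acetyloxy)benzoyl chloride | CC(=O)Oc1ccccc1C(Cl)=O | starting material
25 | (3R,3aS,4S,8aR)-3-hydroxy-6,8a-dimethyl-3-(propan-2-yl)-1,2,3,3a,4,5,8,8a-octahydroazulen-4-yl 2-(acetyloxy)benzoate | CC1=CC[C@@]2(C)CC[C@@](O)(C(C)C)[C@@H]2[C@@H](OC(=O)c2ccccc2OC(C)=O)C1 | intermediate
26 | (3R,3aS,4S,8aR)-3-hydroxy-6,8a-dimethyl-3-(propan-2-yl)-1,2,3,3a,4,5,8,8a-octahydroazulen-4-yl 2-hydroxybenzoate | CC1=CC[C@@]2(C)CC[C@@](O)(C(C)C)[C@@H]2[C@@H](OC(=O)c2ccccc2O)C1 | target

Total step count: 14. Longest linear sequence: 13 steps (steps 1–8 and 10–14; step 9 is a side branch).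

Steps most likely to fail

Step 10. Rhodium may fail to bind the hindered, electron-rich enol ether alkene of 15, so that insertion into C5–C10 never starts, or the alkyne may be consumed by oligomerisation before it captures the rhodacycle. The fallback sets out from 13 and comes back at 23; it leaves the C6 oxygen out of the cycloaddition and brings it in afterwards. Ketone 13 is converted with KN(SiMe3)2 and PhNTf2 into the enol triflate F1, which Pd(OAc)2/PPh3 with Bu3N and HCO2H should reduce to the plain vinylcyclopropane F2, a 1-alkyl-1-vinylcyclopropane of the substrate class on which the intermolecular cycloaddition is best established. The conditions of step 10 with 18 should then give the diene F3. Hydroboration (BH3·THF, then NaBO3·4H2O) should take place at the trisubstituted C5=C6 alkene, the silylated tetrasubstituted C8=C9 alkene being shielded. Syn addition from the α-face, anti to the C1 methyl group and the C4 silyl ether, puts hydrogen on C5 and boron on C6 and after oxidation gives the alcohol F4 with H-5 and the C6 hydroxyl both α. Bu4NF then removes the triethylsilyl ether and the alkenylsilane together and gives 23.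

Step 11. The proton may reach C5 with poor facial selectivity and give the cis-fused ketone, or the freed β-hydroxy ketone may lose water. The fallback sets out from 19 and comes back at 21; it replaces kinetic protonation by thermodynamic control. Bu4NF buffered with AcOH at −40 °C cleaves only the enol ether and gives 20 mixed with its C5 epimer, the cis-fused ketone F5. While the silyl group on C9 still disfavours migration of the C8=C9 alkene into conjugation, brief treatment with 1,8-diazabicyclo[5.4.0]undec-7-ene should epimerise F5 to the trans-fused 20, in which the C6 carbonyl is trans to the isopropyl group on C4. Isolated 20 is then desilylated with HF·pyridine to 21.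

Step 6. The methylene may be delivered to the wrong alkene face, or the tetrasubstituted alkene next to the quaternary C4 may not react. The fallback sets out from 9 and comes back at 13, bypassing 10 and 12. It is a conjugate addition–ring closure with dimethylsulfoxonium methylide (Me3S(O)I, NaH, DMSO, 50 °C; Corey–Chaykovsky cyclopropanation) on the enone, in which the ylide should attack C1 anti to the bulky silyl ether; it makes no compound outside the list (F0).

Further compounds
F1 | step 10 | 1-[(1R,2R,5R)-5-methyl-2-(propan-2-yl)-2-(triethylsilyloxy)bicyclo[3.1.0]hexan-1-yl]ethenyl trifluoromethanesulfonate | C=C(OS(=O)(=O)C(F)(F)F)[C@]12C[C@@]1(C)CC[C@@]2(O[Si](CC)(CC)CC)C(C)C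
F2 | step 10 | {[(1R,2R,5R)-1-ethenyl-5-methyl-2-(propan-2-yl)bicyclo[3.1.0]hexan-2-yl]oxy}triethylsilane | C=C[C@]12C[C@@]1(C)CC[C@@]2(O[Si](CC)(CC)CC)C(C)C
F3 | step 10 | benzyl(dimethyl)[(3R,8aR)-6,8a-dimethyl-3-(propan-2-yl)-3-(triethylsilyloxy)-1,2,3,5,8,8a-hexahydroazulen-7-yl]silane | CC1=C([Si](C)(C)Cc3ccccc3)C[C@@]2(C)CC[C@@](O[Si](CC)(CC)CC)(C(C)C)C2=CC1
F4 | step 10 | (3R,3aS,4S,8aR)-7-[benzyl(dimethyl)silyl]-6,8a-dimethyl-3-(propan-2-yl)-3-(triethylsilyloxy)-1,2,3,3a,4,5,8,8a-octahydroazulen-4-ol | CC1=C([Si](C)(C)Cc3ccccc3)C[C@@]2(C)CC[C@@](O[Si](CC)(CC)CC)(C(C)C)[C@@H]2[C@@H](O)C1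
F5 | step 11 | (3R,3aS,8aR)-7-[benzyl(dimethyl)silyl]-6,8a-dimethyl-3-(propan-2-yl)-3-(triethylsilyloxy)-2,3,3a,5,8,8a-hexahydroazulen-4(1H)-one (cis-fused C5 epimer of 20) | CC1=C([Si](C)(C)Cc3ccccc3)C[C@@]2(C)CC[C@@](O[Si](CC)(CC)CC)(C(C)C)[C@H]2C(=O)C1
F0 | step 6 | none | none
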